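**Retrosynthetic overview**
1. Target 9 ⇐ tetra-O-benzyl dihydroflavonol 8 by hydrogenolysis of the four benzyl ethers.
2. Ring C of 8 (the C3–O and C2–O1 bonds and both stereocentres) ⇐ 2'-hydroxychalcone 6 by one enantioselective epoxidation / 6-endo phenol–epoxide opening cascade.
3. 6 ⇐ acetophenone 4 + 4-(benzyloxy)benzaldehyde 5 (Claisen–Schmidt).
4. 4 ⇐ phloroacetophenone 1 + 4-hydroxybenzyl alcohol 2: Friedel–Crafts C-benzylation to 3, then tri-O-benzylation that leaves only the chelated OH next to the C-benzyl group free. That oxygen becomes O1, which places the benzyl group at C8.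
5. Rings A, B and the benzyl ring are bought; ring C is the only ring formed, and it is formed last.

Assumption: the sense of induction of the proposed scandium catalyst cannot be predicted with certainty. The ligand antipode that gives the (2R,3S)-epoxide is used, and the configuration of 8 is checked by circular dichroism.

**Step 1**
Reactants: 1 1-(2,4,6-trihydroxyphenyl)ethanone (phloroacetophenone); 2 4-(hydroxymethyl)phenol (4-hydroxybenzyl alcohol)
Product: 3 1-[2,4,6-trihydroxy-3-(4-hydroxybenzyl)phenyl]ethanone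
Conditions: 1 (3 equiv), 2 added over 4 h, p-TsOH·H2O (10 mol %), 1,4-dioxane, 60 °C; excess 1 recovered
Reagents that add atoms: none
Why: Acid-catalysed Friedel–Crafts hydroxybenzylation, in which the ionised p-hydroxybenzylic alcohol is captured by the most nucleophilic ring carbon of the phloroglucinol nucleus (C3 and C5 are equivalent), while excess 1 and slow addition of 2 hold back double benzylation and water is the only co-product.

**Step 2**
Reactants: 3 1-[2,4,6-trihydroxy-3-(4-hydroxybenzyl)phenyl]ethanone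
Product: 4 1-{4,6-bis(benzyloxy)-3-[4-(benzyloxy)benzyl]-2-hydroxyphenyl}ethanone
Conditions: BnBr (3.1 equiv), K2CO3 (3.3 equiv), DMF, rt, 16 h
Reagents that add atoms: benzyl bromide, BrCc1ccccc1
Why: Williamson etherification under weak-base control, in which the para-OH, the remote phenol and the less hindered ortho-OH are benzylated while the 2-OH wedged between the acetyl and the C-benzyl group stays free, because it is the more hindered one and is locked in the hydrogen bond to the carbonyl, as is usual for 3-C-alkylphloroacetophenones.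

**Step 3**
Reactants: 4 1-{4,6-bis(benzyloxy)-3-[4-(benzyloxy)benzyl]-2-hydroxyphenyl}ethanone; 5 4-(benzyloxy)benzaldehyde
Product: 6 (E)-1-{4,6-bis(benzyloxy)-3-[4-(benzyloxy)benzyl]-2-hydroxyphenyl}-3-[4-(benzyloxy)phenyl]prop-2-en-1-one
Conditions: 50% aq KOH, EtOH/THF, rt, 48 h; then cold 1 M HCl
Reagents that add atoms: none
Why: Claisen–Schmidt (crossed aldol) condensation, in which the aldehyde has no α-hydrogen, the chelated 2'-phenoxide does not cyclise in cold strong base, and the E-enone forms under thermodynamic control with water as the only co-product.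

**Step 4**
Reactants: 6 (E)-1-{4,6-bis(benzyloxy)-3-[4-(benzyloxy)benzyl]-2-hydroxyphenyl}-3-[4-(benzyloxy)phenyl]prop-2-en-1-one
Product: 8 (2R,3R)-5,7-bis(benzyloxy)-8-[4-(benzyloxy)benzyl]-2-[4-(benzyloxy)phenyl]-3-hydroxy-2,3-dihydro-4H-chromen-4-one, via chalcone epoxide 7 (not isolated)
Conditions: Sc(OTf)3 (10 mol %), chiral N,N'-dioxide ligand (12 mol %, whichever antipode gives 7; two pipecolic acid 2,6-diisopropylanilide units joined at nitrogen by a propane-1,3-diyl chain), iPr2NEt (10 mol %), 35% aq H2O2 (1.5 equiv), THF, 0 °C, 24 h; then p-TsOH·H2O (20 mol %), 0 °C to rt, 2 h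
Reagents that add atoms: hydrogen peroxide, OO
Why: Proposed new method: a chelation-directed enantioselective epoxidation / 6-endo phenol–epoxide cyclisation cascade on a free 2'-hydroxychalcone. The 2-acylphenoxide of 6 binds the chiral trivalent scandium N,N'-dioxide complex as an O,O-chelate, which lowers the enone LUMO, shields one π-face and holds the phenoxide oxygen on the carbonyl-oxygen side, away from C-β, so that oxa-Michael closure to the flavanone and the base-type aurone path are shut off. H2O2 adds to C-β on the open face and the scandium enolate closes (Weitz–Scheffer mechanism) to the (2R,3S)-epoxide 7, which fixes C3. The added acid then frees the phenol, which opens the activated p-benzyloxybenzylic C-β in 6-endo mode with inversion to set C2 (2,3-trans, both substituents equatorial). The closest known reactions are the N,N'-dioxide–Sc(OTf)3-catalysed epoxidation of chelating enones with H2O2 and the acid-mediated cyclisation of 2'-O-protected chalcone epoxides to trans-dihydroflavonols; neither has been shown on a free 2'-hydroxychalcone or run as one enantioselective cascade.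

**Step 5**
Reactants: 8 (2R,3R)-5,7-bis(benzyloxy)-8-[4-(benzyloxy)benzyl]-2-[4-(benzyloxy)phenyl]-3-hydroxy-2,3-dihydro-4H-chromen-4-one
Product: 9 (2R,3R)-3,5,7-trihydroxy-8-(4-hydroxybenzyl)-2-(4-hydroxyphenyl)-2,3-dihydro-4H-chromen-4-one
Conditions: H2 (1 atm), 10% Pd/C, THF/MeOH 1:1, rt, stopped after uptake of 4 equiv
Reagents that add atoms: none
Why: Heterogeneous catalytic hydrogenolysis of the four O-benzyl ethers under neutral conditions, which leaves the diarylmethane, the aryl ketone and the C2–O1 bond intact and touches neither stereocentre.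

**Compound list**
1 | 1-(2,4,6-trihydroxyphenyl)ethanone (phloroacetophenone) | CC(=O)c1c(O)cc(O)cc1O | starting material
2 | 4-(hydroxymethyl)phenol (4-hydroxybenzyl alcohol) | OCc1ccc(O)cc1 | starting material
3 | 1-[2,4,6-trihydroxy-3-(4-hydroxybenzyl)phenyl]ethanone | CC(=O)c1c(O)cc(O)c(Cc2ccc(O)cc2)c1O | intermediate
4 | 1-{4,6-bis(benzyloxy)-3-[4-(benzyloxy)benzyl]-2-hydroxyphenyl}ethanone | CC(=O)c1c(OCc2ccccc2)cc(OCc2ccccc2)c(Cc2ccc(OCc3ccccc3)cc2)c1O | intermediate
5 | 4-(benzyloxy)benzaldehyde | O=Cc1ccc(OCc2ccccc2)cc1 | starting material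
6 | (E)-1-{4,6-bis(benzyloxy)-3-[4-(benzyloxy)benzyl]-2-hydroxyphenyl}-3-[4-(benzyloxy)phenyl]prop-2-en-1-one | O=C(/C=C/c1ccc(OCc2ccccc2)cc1)c1c(OCc2ccccc2)cc(OCc2ccccc2)c(Cc2ccc(OCc3ccccc3)cc2)c1O | intermediate
7 | {4,6-bis(benzyloxy)-3-[4-(benzyloxy)benzyl]-2-hydroxyphenyl}{(2R,3S)-3-[4-(benzyloxy)phenyl]oxiran-2-yl}methanone | O=C([C@@H]1O[C@H]1c2ccc(OCc3ccccc3)cc2)c2c(OCc3ccccc3)cc(OCc3ccccc3)c(Cc3ccc(OCc4ccccc4)cc3)c2O | intermediate
8 | (2R,3R)-5,7-bis(benzyloxy)-8-[4-(benzyloxy)benzyl]-2-[4-(benzyloxy)phenyl]-3-hydroxy-2,3-dihydro-4H-chromen-4-one | O=C1c2c(OCc3ccccc3)cc(OCc3ccccc3)c(Cc3ccc(OCc4ccccc4)cc3)c2O[C@H](c2ccc(OCc3ccccc3)cc2)[C@H]1O | intermediate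
9 | (2R,3R)-3,5,7-trihydroxy-8-(4-hydroxybenzyl)-2-(4-hydroxyphenyl)-2,3-dihydro-4H-chromen-4-one | O=C1c2c(O)cc(O)c(Cc3ccc(O)cc3)c2O[C@H](c2ccc(O)cc2)[C@H]1O | target

**Totals**
Total step count: 5. Longest linear sequence: 5 steps (1 → 3 → 4 → 6 → 8 → 9).

**Three steps most likely to fail**

Step 1, the mono-C-benzylation. The unprotected benzylic alcohol can self-condense, and 3 can be benzylated a second time at C5. The fallback sets out from 1 and comes back at 4. Instead of an acid-generated benzylic cation, the phenoxide of 1 (NaOMe, MeOH, 0 °C to rt) is C-alkylated with the O-protected halide 4-(benzyloxy)benzyl chloride, which cannot self-condense. This gives 1-{3-[4-(benzyloxy)benzyl]-2,4,6-trihydroxyphenyl}ethanone F1. Twofold O-benzylation of F1 (BnBr 2.05 equiv, K2CO3, DMF, rt) then gives 4, so step 2 is covered as well.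

Step 2, the question of which ortho-hydroxyl stays free. If the wrong one, or a mixture, is left free, the benzyl group would end at C6 of the flavonoid. The fallback sets out from 1 and comes back at 4, and it fixes the regiochemistry by introducing the carbon substituent after the oxygens are differentiated. Compound 1 is di-O-benzylated (BnBr 2.05 equiv, K2CO3, acetone, reflux) to the well-known 1-[2,4-bis(benzyloxy)-6-hydroxyphenyl]ethanone F2, whose only free OH is the chelated one. Iodination with N-iodosuccinimide (cat. p-TsOH·H2O, CH2Cl2, 0 °C) should go ortho to that OH, at the less crowded open position (the other lies between two benzyloxy groups), to give 1-[4,6-bis(benzyloxy)-2-hydroxy-3-iodophenyl]ethanone F3; the position is confirmed by HMBC and NOE. Negishi coupling of F3 (Pd(OAc)2/SPhos, THF, rt, slow addition, free OH tolerated) with 4-(benzyloxy)benzylzinc chloride F4, made from 4-(benzyloxy)benzyl chloride with Zn dust and LiCl in THF, gives 4.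

Step 4, the proposed cascade. The doubly electron-rich enone may be epoxidised slowly. The chelate may give low enantioselectivity. The labile p-alkoxyphenyl epoxide may leak to the cis isomer or to rearranged products; the cis isomer is removed by chromatography or crystallisation of 8 and does not erode the enantiomeric purity of the trans product. The fallback uses known chemistry, sets out from 6 and comes back at 8. The 2'-OH is capped with MOMCl/NaH (THF/DMF, 0 °C) to give (E)-1-{4,6-bis(benzyloxy)-3-[4-(benzyloxy)benzyl]-2-(methoxymethoxy)phenyl}-3-[4-(benzyloxy)phenyl]prop-2-en-1-one F5. Juliá–Colonna epoxidation (poly-L-leucine, urea–hydrogen peroxide, DBU, THF, rt) gives {4,6-bis(benzyloxy)-3-[4-(benzyloxy)benzyl]-2-(methoxymethoxy)phenyl}{(2R,3S)-3-[4-(benzyloxy)phenyl]oxiran-2-yl}methanone F6. HCl in MeOH/THF (0 °C to rt) then removes the MOM group, and the freed phenol opens the epoxide 6-endo at the benzylic carbon with inversion to give 8.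

**Further compounds**
F1 | step 1 | 1-{3-[4-(benzyloxy)benzyl]-2,4,6-trihydroxyphenyl}ethanone | CC(=O)c1c(O)cc(O)c(Cc2ccc(OCc3ccccc3)cc2)c1O
F2 | step 2 | 1-[2,4-bis(benzyloxy)-6-hydroxyphenyl]ethanone | CC(=O)c1c(O)cc(OCc2ccccc2)cc1OCc1ccccc1
F3 | step 2 | 1-[4,6-bis(benzyloxy)-2-hydroxy-3-iodophenyl]ethanone | CC(=O)c1c(OCc2ccccc2)cc(OCc2ccccc2)c(I)c1O
F4 | step 2 | 4-(benzyloxy)benzylzinc chloride | Cl[Zn]Cc1ccc(OCc2ccccc2)cc1
F5 | step 4 | (E)-1-{4,6-bis(benzyloxy)-3-[4-(benzyloxy)benzyl]-2-(methoxymethoxy)phenyl}-3-[4-(benzyloxy)phenyl]prop-2-en-1-one | O=C(/C=C/c1ccc(OCc2ccccc2)cc1)c1c(OCc2ccccc2)cc(OCc2ccccc2)c(Cc2ccc(OCc3ccccc3)cc2)c1OCOC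
F6 | step 4 | {4,6-bis(benzyloxy)-3-[4-(benzyloxy)benzyl]-2-(methoxymethoxy)phenyl}{(2R,3S)-3-[4-(benzyloxy)phenyl]oxiran-2-yl}methanone | O=C([C@@H]1O[C@H]1c2ccc(OCc3ccccc3)cc2)c2c(OCc3ccccc3)cc(OCc3ccccc3)c(Cc3ccc(OCc4ccccc4)cc3)c2OCOC
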